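The readings stem from a simulated flask with constants of no real substance; noise was put on by code.

Which flask ends with more target: violet, with twice grey's enzyme but a time of 15 h, or grey, with a time of 60 h? I reckon it from the two earlier runs.

in all of them: substrate 47 mM
- east: enzyme 8.1 µM; run made earlier
- north-east: enzyme 16 µM; run made earlier
- violet: enzyme 24 µM; time 15 h
- grey: enzyme 12 µM; time 60 h

- east (time / h: target / %, substrate / %): 1.33: 25, 49; 2.50: 40, 25; 4.00: 50, 10; 5.00: 51, 10; 6.00: 49, 4; 8.00: 52, 1
- north-east (time / h: target / %, substrate / %): 0.500: 20, 70; 1.33: 46, 34; 2.50: 61, 15; 4.00: 68, 4; 6.00: 68, 1; 8.00: 71, 0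

(readings scatter by 1.5 percentage points)

- the flask that ends with the higher amount of target, in percent of the substrate charged, or "neither" when 2 percentage points or less lies between them (violet / grey / neither)
- final target, as a percentage of the substrate charged, in violet
- final target, as a percentage of the substrate charged, in grey



The readings do not add up to the charge. At the last reading, east lacks 47.0% and north-east 29.0%. I call this the missing share, and I take target over missing share, a selectivity factor, as proportional to [enzyme]. Pooling the runs gives 0.147 µM⁻¹, so the first level of the curve is 78.0% in violet and 63.9% in grey. North-east's first slope, scaled to grey's [enzyme], is 0.300 h⁻¹ of the charge, and drawn straight it meets grey's level at the knee, 2.13 h.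

Substrate reads 1% in east and 0% in north-east at 8.00 h, so for these late readings I freeze it as negligible and follow the missing share. From 6.00 h to 8.00 h, the missing shares of the two runs, added together, fall from 78.0% to 76.0%. That gives the leak, the part of the missing share returning per hour, 0.0130 h⁻¹, a half-life of 53.4 h. This is a weak reading: the fall, 2 percentage points, is smaller than its own scatter, 4.2 points. Violet's time is shorter than that half-life and grey's longer. Taking target as the charge minus the missing share, I get 81.9% in violet and 83.4% in grey. The gap is less than the margin, so I say neither.

The forecast gives 77% for violet and 62% for grey, names violet as the flask that ends higher, and remarks “Target looks flat once substrate is gone”; it differs from my reckoning.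

Violet ends at 80.2% and grey at 80.8%, so the answer is neither.

    2 substrate → homo dimer (k = 0.00670 M⁻¹ h⁻¹)
    substrate + enzyme → target + enzyme, rate k2*[substrate]^1.5*[enzyme]/(1 + ([substrate]/Kh2)^1.5) (19.0 mM, k = 5.80 × 10⁵ M⁻¹·⁵ h⁻¹)
    substrate ⇌ dormant form (K = 8.70, k = 0.260 h⁻¹)

In grey the missing share is nearly all dormant form, which falls from 25.6% at 30.0 h to 17.9% at 60.0 h. Carrying violet's 18.8% at 15.0 h forward by the leak to 25.0 h gives 16.5%, and violet read at that time holds 16.1% dormant form beside 83.0% target.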